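**Retrosynthetic overview**
1. Target 9 ⇐ substrate-controlled epoxidation of the Z-oxocene 8 (oxirane last).
2. 8 ⇐ ring-closing metathesis of diene 7 (eight-membered ether ring); 7 ⇐ Wittig methylenation of ketone 6.
3. 6 ⇐ key step: catalytic asymmetric bromonium-initiated bicyclization of the acyclic diallyl ketal 3. Rings A and B close in one operation and the C8 cation takes an allyloxy group from the ketal.
4. 3 ⇐ (5E,9E)-farnesylacetone 1 + allyloxytrimethylsilane 2.
5. Ring order: A and B together, then the oxocene, then the oxirane.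

Numbering: labdane numbering is used for bicyclic and tricyclic compounds (C1–C10 decalin, C11–C16 side chain, C17 on C8, C18/C19 on C4, C20 on C10). The target is (3R,5S,8S,9S,10R,13S,14R), i.e. the ent-labdane series with equatorial Br, trans-decalin, equatorial O and axial methyl at C8.

The BINOL thiophosphoramide is used as the enantiomer that delivers Br+ to the Re face of the terminal alkene CH of 3 (C13 of 3). Compound 1 is bought as the single (5E,9E) isomer.

Step 1
Reactants: 1 (5E,9E)-farnesylacetone; 2 allyloxytrimethylsilane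
Product: 3 (5E,9E)-6,10,14-trimethyl-2,2-bis(prop-2-en-1-yloxy)pentadeca-5,9,13-triene (farnesylacetone diallyl ketal)
Conditions: 2 (2.2 equiv), Me3SiOTf (2 mol %), CH2Cl2, −78 °C; pyridine quench; base-washed silica
Reagents that add atoms: allyloxytrimethylsilane, C=CCO[Si](C)(C)C
Why: Noyori ketalization, in which Me3SiOTf-catalysed exchange of the ketone with two alkoxysilanes gives the acyclic ketal under aprotic conditions at −78 °C that neither isomerize the E-alkenes nor start a cationic cyclization; no stereocenter is formed.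

Step 2
Reactants: 3 farnesylacetone diallyl ketal
Product: 6 4-[(1S,2S,4aS,6R,8aR)-2-(allyloxy)-6-bromo-2,5,5,8a-tetramethyldecahydronaphthalen-1-yl]butan-2-one, via cyclic O-allyl oxonium ion 4 (not isolated), via O-allyl oxocarbenium ion 5 (not isolated)
Conditions: DBDMH (1.1 equiv), 3,3′-bis(2,4,6-triisopropylphenyl)-1,1′-binaphthalene-2,2′-diyl N-[3,5-bis(trifluoromethyl)phenyl]thiophosphoramide (10 mol %, the antipode that gives 6), toluene–CH2Cl2, −90 °C; then aq. oxalic acid, THF, 0 °C
Reagents that add atoms: 1,3-dibromo-5,5-dimethylhydantoin (DBDMH), CC1(C)N(Br)C(=O)N(Br)C1=O; water, O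
Why: Proposed new method: the sulfur Lewis base of the thiophosphoramide takes Br+ from DBDMH and delivers it to the Re face of the terminal alkene CH of 3 (this carbon becomes C3, set R); the bromonium is opened in a chair–chair antiperiplanar cascade across the 9E and 5E alkenes (sets C5, C10 and C9, trans ring fusion, equatorial Br); the tertiary C8 cation is taken on its equatorial face by a ketal oxygen through a six-membered ring (sets C8) to give oxonium 4, which breaks at the O–C13 bond to the oxocarbenium 5 and so leaves the allyloxy group on C8, 5 being hydrolysed on work-up; the monosubstituted allyl alkenes are too electron-poor to compete for Br+; closest known reaction types are the catalytic asymmetric bromonium polyene cyclization of homogeranyl arenes with this catalyst class and DBDMH, the carbonyl-oxygen-terminated cyclization of farnesylacetone to sclareol oxide, and RO-6 neighbouring-group participation of acetal oxygens with alkoxy transfer.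

Step 3
Reactants: 6 (3R,5S,8S,9S,10R)-8-allyloxy-3-bromo-14,15-dinorlabdan-13-one
Product: 7 (3R,5S,8S,9S,10R)-8-allyloxy-3-bromo-14,15-dinorlabd-13(16)-ene
Conditions: Ph3PCH3Br, KOtBu, THF, 0 °C to rt
Reagents that add atoms: methyltriphenylphosphonium bromide, C[P+](c1ccccc1)(c1ccccc1)c1ccccc1.[Br-]
Why: Wittig methylenation of an unhindered methyl ketone; the ylide leaves the equatorial neopentyl-type secondary bromide (no antiperiplanar hydrogen for E2, SN2 blocked) and the allyl ether alone, and no stereocenter is touched.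

Step 4
Reactants: 7 diene
Product: 8 (3R,5S,8S,9S,10R,13Z)-3-bromo-8,15-epoxylabd-13-ene (tricyclic Z-oxocene)
Conditions: second-generation Hoveyda–Grubbs catalyst RuCl2(H2IMes)(=CH-C6H4-2-OiPr) (10 mol %), 1,4-benzoquinone (20 mol %), toluene (2 mM), 80 °C, Ar sparge
Reagents that add atoms: none
Why: Ring-closing metathesis, in which the O-allyl and 3-methylbut-3-enyl arms sit trans-diequatorial (gauche) on adjacent carbons of the rigid decalin and so are preorganized for eight-membered ring closure, the ring size forces the Z trisubstituted alkene, loss of ethylene drives the reaction, and benzoquinone suppresses allyl ether isomerization.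

Step 5
Reactants: 8 tricyclic Z-oxocene
Product: 9 (3R,5S,8S,9S,10R,13S,14R)-3-bromo-8,15:13,14-diepoxylabdane (target CNP0311742.1)
Conditions: DMDO (1.2 equiv), acetone–CH2Cl2, −20 °C to 0 °C
Reagents that add atoms: dimethyldioxirane (DMDO), CC1(C)OO1
Why: Stereospecific syn epoxidation of the Z alkene by a dioxirane (cis epoxide); by hand conformational analysis (not computed), the favoured oxocene conformer has C12 anti to C10 and C15 anti to the axial C17 methyl, so the alkene hangs below the decalin with its inner face against axial H-7 and H-9, and attack on the open outer face gives the 13S,14R epoxide.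

**Compound list**
1 | (5E,9E)-farnesylacetone, (5E,9E)-6,10,14-trimethylpentadeca-5,9,13-trien-2-one | CC(=O)CC/C=C(\C)CC/C=C(\C)CCC=C(C)C | starting material
2 | allyloxytrimethylsilane | C=CCO[Si](C)(C)C | starting material
3 | (5E,9E)-6,10,14-trimethyl-2,2-bis(prop-2-en-1-yloxy)pentadeca-5,9,13-triene | CC(OCC=C)(OCC=C)CC/C=C(\C)CC/C=C(\C)CCC=C(C)C | intermediate
4 | cyclic O-allyl oxonium ion: rings A and B closed, six-membered ring C8–O+(allyl)–C13(Me)(O-allyl)–C12–C11–C9, C13 configuration immaterial | CC1(C)[C@H](Br)CC[C@]2(C)[C@@H]1CC[C@]1(C)[O+](CC=C)C(C)(OCC=C)CC[C@@H]21 | intermediate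
5 | O-allyl oxocarbenium ion of ketone 6 (8-O-allyl ether in place) | CC1(C)[C@H](Br)CC[C@]2(C)[C@@H]1CC[C@](C)(OCC=C)[C@H]2CCC(C)=[O+]CC=C | intermediate
6 | 4-[(1S,2S,4aS,6R,8aR)-2-(allyloxy)-6-bromo-2,5,5,8a-tetramethyldecahydronaphthalen-1-yl]butan-2-one | CC1(C)[C@H](Br)CC[C@]2(C)[C@@H]1CC[C@](C)(OCC=C)[C@H]2CCC(C)=O | intermediate
7 | (3R,5S,8S,9S,10R)-8-allyloxy-3-bromo-14,15-dinorlabd-13(16)-ene (side chain on C9: CH2CH2C(CH3)=CH2) | CC1(C)[C@H](Br)CC[C@]2(C)[C@@H]1CC[C@](C)(OCC=C)[C@H]2CCC(C)=C | intermediate
8 | (3R,5S,8S,9S,10R,13Z)-3-bromo-8,15-epoxylabd-13-ene | CC1(C)[C@H](Br)CC[C@]2(C)[C@@H]1CC[C@]1(C)OC/C=C(C)\CC[C@@H]21 | intermediate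
9 | (3R,5S,8S,9S,10R,13S,14R)-3-bromo-8,15:13,14-diepoxylabdane | CC1(C)[C@H](Br)CC[C@]2(C)[C@@H]1CC[C@]1(C)OC[C@H]3O[C@@]3(C)CC[C@@H]21 | target

**Totals**
Total step count: 5. Longest linear sequence: 5 steps (1 → 3 → 6 → 7 → 8 → 9).

**Steps most likely to fail, with fallbacks**

Step 2 (key cascade). Risks are Br+ delivery to an internal alkene, incomplete allyloxy transfer, and moderate ee (6 or 8 can be recrystallized to raise it). The fallback sets out from 1 and comes back at 7. The same thiophosphoramide/DBDMH system (with the catalyst enantiomer that delivers F1) is applied to ketone 1 itself, so that the carbonyl oxygen ends the cascade in the known sclareol-oxide mode and gives the tricyclic enol ether (3R,5S,8S,9S,10R)-3-bromo-8,13-epoxy-14,15-dinorlabd-12-ene F1. Aqueous oxalic acid in THF opens it to the hydroxy ketone (3R,5S,8S,9S,10R)-3-bromo-8-hydroxy-14,15-dinorlabdan-13-one F2. Excess Ph3P=CH2 in THF gives the alkenol (3R,5S,8S,9S,10R)-3-bromo-14,15-dinorlabd-13(16)-en-8-ol F3. KH and allyl bromide in THF–DMF then etherify the tertiary alkoxide to 7.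

Step 4 (metathesis to a trisubstituted eight-membered ring). Risks are dimerization and a sluggish 1,1-disubstituted alkene. The fallback sets out from 6 and comes back at 8. Ozonolysis of the only alkene of 6 (O3, CH2Cl2, −78 °C; PPh3) gives the keto aldehyde 2-{[(3R,5S,8S,9S,10R)-3-bromo-13-oxo-14,15-dinorlabdan-8-yl]oxy}acetaldehyde F4. An intramolecular McMurry coupling with low-valent titanium (TiCl3(DME)1.5, Zn–Cu, DME, reflux, syringe-pump addition) joins C13 to C14 and gives the Z-oxocene 8. The Wittig step is then not needed.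

Step 5 (facial selectivity of the epoxidation). The risk is that the oxidant takes the other alkene face. The fallback sets out from 8 and comes back at 9. NBS in THF–water at 0 °C places Br+ on the face the oxidant prefers, and water opens the bromonium anti at the tertiary C13 to give the bromohydrin (3R,5S,8S,9S,10R,13S,14S)-3,14-dibromo-8,15-epoxylabdan-13-ol F5. K2CO3 in MeOH closes it with inversion at C14 to the epoxide of the opposite face, 9.

**Further compounds**
F1 | step 2 | (3R,5S,8S,9S,10R)-3-bromo-8,13-epoxy-14,15-dinorlabd-12-ene | CC1(C)[C@H](Br)CC[C@]2(C)[C@@H]1CC[C@]1(C)OC(C)=CC[C@@H]21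
F2 | step 2 | (3R,5S,8S,9S,10R)-3-bromo-8-hydroxy-14,15-dinorlabdan-13-one | CC1(C)[C@H](Br)CC[C@]2(C)[C@@H]1CC[C@](C)(O)[C@H]2CCC(C)=O
F3 | step 2 | (3R,5S,8S,9S,10R)-3-bromo-14,15-dinorlabd-13(16)-en-8-ol | CC1(C)[C@H](Br)CC[C@]2(C)[C@@H]1CC[C@](C)(O)[C@H]2CCC(C)=C
F4 | step 4 | 2-{[(3R,5S,8S,9S,10R)-3-bromo-13-oxo-14,15-dinorlabdan-8-yl]oxy}acetaldehyde | CC1(C)[C@H](Br)CC[C@]2(C)[C@@H]1CC[C@](C)(OCC=O)[C@H]2CCC(C)=O
F5 | step 5 | (3R,5S,8S,9S,10R,13S,14S)-3,14-dibromo-8,15-epoxylabdan-13-ol | CC1(C)[C@H](Br)CC[C@]2(C)[C@@H]1CC[C@]1(C)OC[C@H](Br)[C@@](C)(O)CC[C@@H]21
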